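**Plan**

1. Retrosynthesis (germacrane numbering: C1/C10 epoxide, C4=C5 alkene, C6 and C8 OAc, C7 i-Pr, C14 CHO): the epoxy-aldehyde comes from the C14 allylic alcohol and the C8 acetate from a C8 ketone. The cyclodecadienone is then reconnected C5–C8 to a bicyclo[6.2.0]dec-5-ene, so the ten-membered ring is the product of a Grob fragmentation (two-carbon ring expansion, 8 → 10).
2. The bicycle is cut at C1=C10 (ring-closing metathesis), C3–C4 (Grignard addition), C8–C9 (Barbier allylation) and C5–C8/C6–C7 ([2+2] of isopropylketene with an enol ether).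
3. Forward: cyclobutanone (C5–C8) → two side arms → eight-membered ring (RCM) → ten-membered ring (fragmentation) → C8 reduction and acetylation → epoxide → aldehyde.
4. Stereochemistry: a carbinol centre from CBS reduction steers the ketene cycloaddition (C6, C7; cis on the four-membered ring) and is then erased. Felkin–Anh addition sets C4 relative to C5, and the antiperiplanar fragmentation converts this into the E-alkene. C8 comes from a hydroxyl-directed anti reduction and the epoxide from Sharpless reagent control.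
5. Enabling feature: the C8 oxygen and the C4=C5 alkene are γ-related through C5, and C5 and C8 are spanned by the two-carbon unit C6–C7. Bonding C5 to C8 makes these four atoms a strained four-membered ring fused to an eight-membered ring (C8–C9–C10–C1–C2–C3–C4–C5), and its fusion bond breaks with formation of ketone and alkene.

Key step: step 13

Assumption: in step 4 the ketene is taken to add to the enol-ether face predicted by the inside-alkoxy model (allylic C–O inside, methyl anti); if the opposite sense prevails, the (R)-CBS catalyst in step 2 supplies the enantiomeric carbinol and nothing else changes.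

Remark on names: in 8, 13–16 and 18 the four-membered ring is numbered C1 = carbon bearing the ketone or tertiary oxygen, C2 = CH(i-Pr), C3 = CH(OPMB), C4 = CH carrying the side chain. PMB = 4-methoxybenzyl, DMB = 3,4-dimethoxybenzyl, TBDPS = tert-butyldiphenylsilyl.

**Route**

Step 1
Reactants: 1 (4-methoxyphenyl)methanol; 2 but-3-yn-2-one
Product: 3 (3E)-4-[(4-methoxyphenyl)methoxy]but-3-en-2-one
Conditions: PMe3 (5 mol %), CH2Cl2, 0 °C → rt
Reagents that add atoms: none
Why: Phosphine-catalysed oxa-Michael addition of the alcohol to the ynone should give the thermodynamically preferred E β-alkoxy enone.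

Step 2
Reactants: 3 (3E)-4-[(4-methoxyphenyl)methoxy]but-3-en-2-one
Product: 4 (2R,3E)-4-[(4-methoxyphenyl)methoxy]but-3-en-2-ol
Conditions: (S)-2-methyl-CBS-oxazaborolidine (10 mol %), BH3·SMe2, THF, −30 °C; MeOH quench
Reagents that add atoms: none
Why: Corey–Bakshi–Shibata reduction treats the alkenyl group as large and the methyl group as small, so the (S)-catalyst should give the (R)-allylic alcohol by 1,2-reduction.

Step 3
Reactants: 4 (2R,3E)-4-[(4-methoxyphenyl)methoxy]but-3-en-2-ol
Product: 5 (1E,3R)-3-[(3,4-dimethoxyphenyl)methoxy]-1-[(4-methoxyphenyl)methoxy]but-1-ene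
Conditions: NaH, 3,4-dimethoxybenzyl chloride, n-Bu4NI (cat.), THF/DMF, 0 °C → rt
Reagents that add atoms: 3,4-dimethoxybenzyl chloride, COc1ccc(CCl)cc1OC
Why: Williamson etherification under basic conditions, which the acid-labile γ-alkoxy allylic alcohol tolerates, installs a DMB ether that DDQ can later remove in the presence of the PMB ether, and the stereocentre is untouched.

Step 4
Reactants: 5 (1E,3R)-3-[(3,4-dimethoxyphenyl)methoxy]-1-[(4-methoxyphenyl)methoxy]but-1-ene; 6 3-methylbutanoyl chloride
Product: 8 (2R,3S,4R)-4-{(1R)-1-[(3,4-dimethoxyphenyl)methoxy]ethyl}-3-[(4-methoxyphenyl)methoxy]-2-(propan-2-yl)cyclobutan-1-one, via 3-methylbut-1-en-1-one (isopropylketene) 7 (not isolated)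
Conditions: Et3N, CH2Cl2, slow addition of 6, rt → 40 °C
Reagents that add atoms: none
Why: Thermal [2+2] cycloaddition of the aldoketene with the enol ether, in which the ketene carbonyl carbon bonds to the β-carbon of the enol ether, addition is suprafacial on the E-alkene (3,4-trans), the isopropyl group ends cis to the neighbouring alkoxy group (usual endo preference of aldoketenes), and the face is chosen by the allylic stereocentre (C–O inside, methyl anti to the incoming ketene).

Step 5
Reactants: 9 2-methylidenepropane-1,3-diol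
Product: 10 2-({[tert-butyl(diphenyl)silyl]oxy}methyl)prop-2-en-1-ol
Conditions: NaH (1.0 equiv), THF, then TBDPSCl (1.0 equiv), 0 °C → rt
Reagents that add atoms: tert-butyl(chloro)diphenylsilane, CC(C)(C)[Si](Cl)(c1ccccc1)c1ccccc1
Why: Monosilylation of the symmetrical diol through its sparingly soluble monosodium alkoxide, which reacts once.

Step 6
Reactants: 10 2-({[tert-butyl(diphenyl)silyl]oxy}methyl)prop-2-en-1-ol
Product: 11 {[2-(bromomethyl)prop-2-en-1-yl]oxy}(tert-butyl)diphenylsilane
Conditions: CBr4, PPh3, CH2Cl2, 0 °C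
Reagents that add atoms: tetrabromomethane, BrC(Br)(Br)Br
Why: Appel bromination of the primary allylic alcohol under neutral conditions leaves the silyl ether intact.

Step 7
Reactants: 8 the cyclobutanone; 11 {[2-(bromomethyl)prop-2-en-1-yl]oxy}(tert-butyl)diphenylsilane
Product: 13 (1R,2R,3S,4R)-1-[2-({[tert-butyl(diphenyl)silyl]oxy}methyl)prop-2-en-1-yl]-4-{(1R)-1-[(3,4-dimethoxyphenyl)methoxy]ethyl}-3-[(4-methoxyphenyl)methoxy]-2-(propan-2-yl)cyclobutan-1-ol, via [2-({[tert-butyl(diphenyl)silyl]oxy}methyl)prop-2-en-1-yl]indium dibromide 12 (not isolated)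
Conditions: In powder, THF/H2O (1:1), rt
Reagents that add atoms: none
Why: Barbier allylation with the non-basic allylindium reagent avoids β-elimination of the 3-alkoxy group and should attack the cyclobutanone anti to the C-3 alkoxy and C-2 isopropyl groups, placing the new arm cis to the C-4 side chain as the later cis ring fusion requires.

Step 8
Reactants: 13 the tertiary cyclobutanol
Product: 14 trimethylsilyl ether of 13 (ring centres 1R,2R,3S,4R; side chain 1R)
Conditions: TMSOTf, Et3N, CH2Cl2, −78 °C
Reagents that add atoms: trimethylsilyl trifluoromethanesulfonate, C[Si](C)(C)OS(=O)(=O)C(F)(F)F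
Why: Silylation of the tertiary cyclobutanol with the silyl triflate masks it so that no β-hydroxy ketone, which would open the four-membered ring by retro-aldol cleavage, can arise in step 10, and this is the group that fluoride removes in step 13.

Step 9
Reactants: 14 the TMS ether
Product: 15 (1R)-1-[cyclobutyl]ethan-1-ol, i.e. 14 with the DMB group removed (ring centres 1R,2R,3S,4R)
Conditions: DDQ (1.1 equiv), CH2Cl2/pH 7 buffer (10:1), 0 °C
Reagents that add atoms: none
Why: Oxidative cleavage of benzyl-type ethers by DDQ is markedly faster for the more electron-rich 3,4-dimethoxybenzyl ether than for the 4-methoxybenzyl ether, so limiting DDQ at 0 °C under buffer should free only the side-chain carbinol.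

Step 10
Reactants: 15 the side-chain alcohol
Product: 16 the C-4 acetylcyclobutane (methyl ketone; ring centres 1R,2R,3S,4R)
Conditions: Dess–Martin periodinane, NaHCO3, CH2Cl2, 0 °C → rt
Reagents that add atoms: none
Why: Dess–Martin oxidation under buffered, non-basic conditions gives the methyl ketone without touching the silyl ethers, and the carbinol stereocentre that directed step 4 disappears here.

Step 11
Reactants: 16 the methyl ketone; 17 but-3-en-1-ylmagnesium bromide
Product: 18 (2R)-2-[cyclobutyl]hex-5-en-2-ol (ring centres 1R,2R,3S,4S)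
Conditions: THF, −78 °C; AcOH quench at −78 °C
Reagents that add atoms: none
Why: Grignard 1,2-addition under Felkin–Anh control, with the fully substituted ring carbon C-1 anti to the nucleophile and the carbonyl oxygen next to C-3, should give the (R) tertiary carbinol whose relationship to C-4 later determines the E-alkene.

Step 12
Reactants: 18 the diene
Product: 19 (1S,2R,5E,8R,9R,10S)-6-({[tert-butyl(diphenyl)silyl]oxy}methyl)-10-[(4-methoxyphenyl)methoxy]-2-methyl-9-(propan-2-yl)-8-[(trimethylsilyl)oxy]bicyclo[6.2.0]dec-5-en-2-ol (ring-cis alkene; E only through the CIP rank of CH2OSi)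
Conditions: Grubbs second-generation catalyst (10 mol %), toluene (2 mM), 60 °C
Reagents that add atoms: none
Why: Ring-closing metathesis between the terminal and the 1,1-disubstituted alkene is helped by the cis-1,2-disubstituted cyclobutane and the two fully substituted carbons, and the eight-membered ring can only hold the ring-cis trisubstituted alkene.

Step 13
Reactants: 19 the bicyclo[6.2.0]dec-5-en-2-ol
Product: 22 (3E,7E,9R,10R)-3-({[tert-butyl(diphenyl)silyl]oxy}methyl)-9-[(4-methoxyphenyl)methoxy]-7-methyl-10-(propan-2-yl)cyclodeca-3,7-dien-1-one (C3=C4 ring-cis, C7=C8 ring-trans), via the C-2 methanesulfonate 20 (not isolated), via the tetrabutylammonium C-8 alkoxide 21 (not isolated)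
Conditions: MsCl, Et3N, CH2Cl2, −40 °C; then TBAF (THF), −78 → −30 °C; pH 7 buffer quench
Reagents that add atoms: none
Why: Mesylation by the sulfene pathway turns the tertiary C-2 hydroxyl into a nucleofuge and fluoride then frees the C-8 cyclobutanolate, whose oxygen lone pair, the C8–C1 ring-fusion bond and the C2–OMs bond can align antiperiplanar so that C8=O, C1=C2 and mesylate form in one concerted heterolytic fragmentation. The closest known reaction type is the Grob (Wharton) fragmentation of 1,3-diol monosulfonates, here fluoride-triggered and driven by release of cyclobutane strain. No ring is closed: the ten-membered ring arises from the eight-membered ring by cleavage of the bond it shares with the cyclobutane, which inserts C-9 and C-10 (two-carbon ring expansion). No new sp3 stereocentre is created; the new stereo-element is the trisubstituted alkene, whose E geometry follows from the (1S,2R) relationship set in step 11, because with the mesylate anti to C-8 the ring carbon C-3 is anti and the methyl group syn to the cyclobutane carbon C-10, while C-9 and C-10 pass unchanged into the product. The step needs fragmentation to outrun E1 loss of the tertiary mesylate and silyl migration, which low temperature, in-situ formation of the mesylate and the strain-assisted cleavage should secure; the TMS ether is far more fluoride-labile than the primary TBDPS ether, and a cold buffered quench protects the β-alkoxy, β,γ-unsaturated ketone from epimerisation, elimination and conjugation.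

Step 14
Reactants: 22 the cyclodecadienone
Product: 23 (3E,7E,9R,10R)-3-({[tert-butyl(diphenyl)silyl]oxy}methyl)-9-hydroxy-7-methyl-10-(propan-2-yl)cyclodeca-3,7-dien-1-one
Conditions: DDQ (1.5 equiv), CH2Cl2/H2O (18:1), 0 °C → rt
Reagents that add atoms: none
Why: DDQ cleavage of the remaining PMB ether under neutral conditions unmasks the hydroxyl without base, so the β-hydroxy ketone should not undergo retro-aldol or elimination.

Step 15
Reactants: 23 the β-hydroxy ketone
Product: 24 (1R,2S,3R,4E,8E)-9-({[tert-butyl(diphenyl)silyl]oxy}methyl)-5-methyl-2-(propan-2-yl)cyclodeca-4,8-diene-1,3-diol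
Conditions: Me4NBH(OAc)3, MeCN/AcOH, −30 °C
Reagents that add atoms: none
Why: Saksena–Evans reduction, in which the free hydroxyl binds boron and delivers hydride intramolecularly through a chair-like six-membered transition state, should give the 1,3-anti diol and hence the (1R) carbinol.

Step 16
Reactants: 24 the diol
Product: 25 (1R,2S,3R,4E,8E)-9-({[tert-butyl(diphenyl)silyl]oxy}methyl)-5-methyl-2-(propan-2-yl)cyclodeca-4,8-diene-1,3-diyl diacetate
Conditions: Ac2O, pyridine, DMAP (cat.), CH2Cl2, 0 °C → rt
Reagents that add atoms: acetic anhydride, CC(=O)OC(C)=O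
Why: DMAP-catalysed acylation of both secondary alcohols, with no stereocentre affected.

Step 17
Reactants: 25 the diacetate
Product: 26 (1R,2S,3R,4E,8E)-9-(hydroxymethyl)-5-methyl-2-(propan-2-yl)cyclodeca-4,8-diene-1,3-diyl diacetate
Conditions: HF·pyridine, pyridine, THF, 0 °C → rt
Reagents that add atoms: none
Why: Buffered fluoride cleavage of the silyl ether frees the primary allylic alcohol under conditions in which acetates neither migrate nor hydrolyse.

Step 18
Reactants: 26 the allylic alcohol
Product: 27 (1R,2S,3R,4E,8R,9R)-8,9-epoxy-9-(hydroxymethyl)-5-methyl-2-(propan-2-yl)cyclodec-4-ene-1,3-diyl diacetate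
Conditions: Ti(Oi-Pr)4, D-(−)-diethyl tartrate, t-BuOOH, 4 Å MS, CH2Cl2, −20 °C
Reagents that add atoms: tert-butyl hydroperoxide, CC(C)(C)OO
Why: Sharpless asymmetric epoxidation is directed by the only free allylic hydroxyl, so the C4=C5 alkene flanked by an acetate is not touched, and with D-(−)-tartrate oxygen should be delivered by reagent control to the face that gives the (8R,9R) epoxide, cis-fused because the alkene is ring-cis.

Step 19
Reactants: 27 the epoxy alcohol
Product: 28 (1R,2S,3R,4E,8R,9S)-8,9-epoxy-9-formyl-5-methyl-2-(propan-2-yl)cyclodec-4-ene-1,3-diyl diacetate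
Conditions: Dess–Martin periodinane, NaHCO3, CH2Cl2, 0 °C
Reagents that add atoms: none
Why: Buffered Dess–Martin oxidation of the primary epoxy alcohol gives the α,β-epoxy aldehyde, whose fully substituted α-carbon cannot epimerise.

**Compound list**

1 | (4-methoxyphenyl)methanol | OCc1ccc(OC)cc1 | starting material
2 | but-3-yn-2-one | CC(=O)C#C | starting material
3 | (3E)-4-[(4-methoxyphenyl)methoxy]but-3-en-2-one | CC(=O)/C=C/OCc1ccc(OC)cc1 | intermediate
4 | (2R,3E)-4-[(4-methoxyphenyl)methoxy]but-3-en-2-ol | C[C@@H](O)/C=C/OCc1ccc(OC)cc1 | intermediate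
5 | (1E,3R)-3-[(3,4-dimethoxyphenyl)methoxy]-1-[(4-methoxyphenyl)methoxy]but-1-ene | C[C@@H](OCc1ccc(OC)c(OC)c1)/C=C/OCc1ccc(OC)cc1 | intermediate
6 | 3-methylbutanoyl chloride | CC(C)CC(=O)Cl | starting material
7 | 3-methylbut-1-en-1-one (isopropylketene) | CC(C)C=C=O | intermediate
8 | (2R,3S,4R)-4-{(1R)-1-[(3,4-dimethoxyphenyl)methoxy]ethyl}-3-[(4-methoxyphenyl)methoxy]-2-(propan-2-yl)cyclobutan-1-one | O=C1[C@H](C(C)C)[C@H](OCc2ccc(OC)cc2)[C@H]1[C@@H](C)OCc3ccc(OC)c(OC)c3 | intermediate
9 | 2-methylidenepropane-1,3-diol | C=C(CO)CO | starting material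
10 | 2-({[tert-butyl(diphenyl)silyl]oxy}methyl)prop-2-en-1-ol | C=C(CO)CO[Si](c1ccccc1)(c1ccccc1)C(C)(C)C | intermediate
11 | {[2-(bromomethyl)prop-2-en-1-yl]oxy}(tert-butyl)diphenylsilane | C=C(CBr)CO[Si](c1ccccc1)(c1ccccc1)C(C)(C)C | intermediate
12 | [2-({[tert-butyl(diphenyl)silyl]oxy}methyl)prop-2-en-1-yl]indium dibromide | C=C(C[In](Br)Br)CO[Si](c1ccccc1)(c1ccccc1)C(C)(C)C | intermediate
13 | (1R,2R,3S,4R)-1-[2-(TBDPS-oxymethyl)prop-2-en-1-yl]-4-{(1R)-1-(DMB-oxy)ethyl}-3-(PMB-oxy)-2-(propan-2-yl)cyclobutan-1-ol | C=C(CO[Si](c1ccccc1)(c1ccccc1)C(C)(C)C)C[C@@]1(O)[C@H](C(C)C)[C@H](OCc2ccc(OC)cc2)[C@H]1[C@@H](C)OCc3ccc(OC)c(OC)c3 | intermediate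
14 | trimethylsilyl ether of 13 (1R,2R,3S,4R; side chain 1R) | C=C(CO[Si](c1ccccc1)(c1ccccc1)C(C)(C)C)C[C@@]1(O[Si](C)(C)C)[C@H](C(C)C)[C@H](OCc2ccc(OC)cc2)[C@H]1[C@@H](C)OCc3ccc(OC)c(OC)c3 | intermediate
15 | (1R)-1-[(1R,2R,3S,4R)-cyclobutyl]ethan-1-ol (14 without DMB) | C=C(CO[Si](c1ccccc1)(c1ccccc1)C(C)(C)C)C[C@@]1(O[Si](C)(C)C)[C@H](C(C)C)[C@H](OCc2ccc(OC)cc2)[C@H]1[C@@H](C)O | intermediate
16 | (1R,2R,3S,4R)-4-acetyl-1-[2-(TBDPS-oxymethyl)prop-2-en-1-yl]-3-(PMB-oxy)-2-(propan-2-yl)-1-(trimethylsilyloxy)cyclobutane | C=C(CO[Si](c1ccccc1)(c1ccccc1)C(C)(C)C)C[C@@]1(O[Si](C)(C)C)[C@H](C(C)C)[C@H](OCc2ccc(OC)cc2)[C@H]1C(C)=O | intermediate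
17 | but-3-en-1-ylmagnesium bromide | C=CCC[Mg]Br | starting material
18 | (2R)-2-[(1R,2R,3S,4S)-cyclobutyl]hex-5-en-2-ol (ring substituents as in 16) | C=C(CO[Si](c1ccccc1)(c1ccccc1)C(C)(C)C)C[C@@]1(O[Si](C)(C)C)[C@H](C(C)C)[C@H](OCc2ccc(OC)cc2)[C@H]1[C@](C)(O)CCC=C | intermediate
19 | (1S,2R,5E,8R,9R,10S)-6-(TBDPS-oxymethyl)-10-(PMB-oxy)-2-methyl-9-(propan-2-yl)-8-(trimethylsilyloxy)bicyclo[6.2.0]dec-5-en-2-ol | C[C@@]1(O)CC/C=C(CO[Si](c2ccccc2)(c2ccccc2)C(C)(C)C)\C[C@@]2(O[Si](C)(C)C)[C@H](C(C)C)[C@H](OCc3ccc(OC)cc3)[C@@H]12 | intermediate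
20 | C-2 methanesulfonate of 19 (configuration unchanged) | C[C@@]1(OS(C)(=O)=O)CC/C=C(CO[Si](c2ccccc2)(c2ccccc2)C(C)(C)C)\C[C@@]2(O[Si](C)(C)C)[C@H](C(C)C)[C@H](OCc3ccc(OC)cc3)[C@@H]12 | intermediate
21 | tetrabutylammonium C-8 alkoxide of 20 (TMS removed) | C[C@@]1(OS(C)(=O)=O)CC/C=C(CO[Si](c2ccccc2)(c2ccccc2)C(C)(C)C)\C[C@@]2([O-])[C@H](C(C)C)[C@H](OCc3ccc(OC)cc3)[C@@H]12.CCCC[N+](CCCC)(CCCC)CCCC | intermediate
22 | (3E,7E,9R,10R)-3-(TBDPS-oxymethyl)-9-(PMB-oxy)-7-methyl-10-(propan-2-yl)cyclodeca-3,7-dien-1-one | COc1ccc(CO[C@@H]2/C=C(\C)CC/C=C(CO[Si](c3ccccc3)(c3ccccc3)C(C)(C)C)\CC(=O)[C@@H]2C(C)C)cc1 | intermediate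
23 | (3E,7E,9R,10R)-3-(TBDPS-oxymethyl)-9-hydroxy-7-methyl-10-(propan-2-yl)cyclodeca-3,7-dien-1-one | O[C@@H]1/C=C(\C)CC/C=C(CO[Si](c2ccccc2)(c2ccccc2)C(C)(C)C)\CC(=O)[C@@H]1C(C)C | intermediate
24 | (1R,2S,3R,4E,8E)-9-(TBDPS-oxymethyl)-5-methyl-2-(propan-2-yl)cyclodeca-4,8-diene-1,3-diol | O[C@@H]1/C=C(\C)CC/C=C(CO[Si](c2ccccc2)(c2ccccc2)C(C)(C)C)\C[C@@H](O)[C@@H]1C(C)C | intermediate
25 | (1R,2S,3R,4E,8E)-9-(TBDPS-oxymethyl)-5-methyl-2-(propan-2-yl)cyclodeca-4,8-diene-1,3-diyl diacetate | CC(=O)O[C@@H]1/C=C(\C)CC/C=C(CO[Si](c2ccccc2)(c2ccccc2)C(C)(C)C)\C[C@@H](OC(C)=O)[C@@H]1C(C)C | intermediate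
26 | (1R,2S,3R,4E,8E)-9-(hydroxymethyl)-5-methyl-2-(propan-2-yl)cyclodeca-4,8-diene-1,3-diyl diacetate | CC(=O)O[C@@H]1/C=C(\C)CC/C=C(CO)\C[C@@H](OC(C)=O)[C@@H]1C(C)C | intermediate
27 | (1R,2S,3R,4E,8R,9R)-8,9-epoxy-9-(hydroxymethyl)-5-methyl-2-(propan-2-yl)cyclodec-4-ene-1,3-diyl diacetate | CC(=O)O[C@@H]1/C=C(\C)CC[C@H]2O[C@@]2(CO)C[C@@H](OC(C)=O)[C@@H]1C(C)C | intermediate
28 | (1R,2S,3R,4E,8R,9S)-8,9-epoxy-9-formyl-5-methyl-2-(propan-2-yl)cyclodec-4-ene-1,3-diyl diacetate | CC(=O)O[C@@H]1/C=C(\C)CC[C@H]2O[C@@]2(C=O)C[C@@H](OC(C)=O)[C@@H]1C(C)C | target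

**Totals and risks**

Total step count: 19. Longest linear sequence: 17 (steps 1–4 and 7–19; steps 5–6 make the allyl bromide).

Steps most likely to fail:

Step 13. The tertiary mesylate may ionise and lose a proton, or the silyl group may migrate to the neighbouring oxygen, before fluoride releases the alkoxide; either would cost yield and the E/Z fidelity, and excess base could eliminate or epimerise the β-alkoxy ketone once formed. Fallback: setting out from 19, the tertiary alcohol is converted with trichloroacetonitrile and catalytic DBU (CH2Cl2, 0 °C) into the isolable tertiary trichloroacetimidate F1. Catalytic TMSOTf at −78 °C then ionises the imidate while the silyl ether oxygen supplies the electrons, an acid-triggered Grob fragmentation in which trichloroacetamide leaves and no base is present. The sequence returns to the route at ketone 22.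

Step 4. The aldoketene may dimerise faster than it adds to the enol ether, facial selectivity relative to the allylic stereocentre may be low (which would erode enantiopurity after step 10), and the amine base may epimerise C-2. Fallback: setting out from 5, the more electrophilic chloro(isopropyl)ketene (from 2-chloro-3-methylbutanoyl chloride and Et3N at 0 °C) is used, giving the α-chlorocyclobutanone F2 at lower temperature. Zinc in acetic acid then removes the chlorine, with protonation of the zinc enolate from the face opposite the alkoxy group restoring the 2,3-cis relationship. The sequence returns at 8.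

Step 12. Oligomerisation by cross-metathesis may outrun ring closure onto the hindered 1,1-disubstituted alkene. Fallback: setting out from 18, ozonolysis of both terminal alkenes (O3, CH2Cl2/MeOH, −78 °C; Me2S) gives the keto-aldehyde F3 (in equilibrium with its lactol). An intramolecular McMurry coupling (TiCl3/Zn–Cu, DME, high dilution) then forms the same trisubstituted, necessarily ring-cis cyclooctene. The sequence returns at 19.

**Further compounds**

F1 | step 13 | C-2 trichloroacetimidate of 19 | C[C@@]1(OC(=N)C(Cl)(Cl)Cl)CC/C=C(CO[Si](c2ccccc2)(c2ccccc2)C(C)(C)C)\C[C@@]2(O[Si](C)(C)C)[C@H](C(C)C)[C@H](OCc3ccc(OC)cc3)[C@@H]12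
F2 | step 4 | (3R,4R)-2-chloro-4-{(1R)-1-[(3,4-dimethoxyphenyl)methoxy]ethyl}-3-[(4-methoxyphenyl)methoxy]-2-(propan-2-yl)cyclobutan-1-one (C-2 configuration left open) | O=C1C(Cl)(C(C)C)[C@H](OCc2ccc(OC)cc2)[C@H]1[C@@H](C)OCc3ccc(OC)c(OC)c3
F3 | step 12 | keto-aldehyde from 18 (both terminal alkenes cleaved; ring centres 1R,2R,3S,4S, carbinol R) | O=C(CO[Si](c1ccccc1)(c1ccccc1)C(C)(C)C)C[C@@]1(O[Si](C)(C)C)[C@H](C(C)C)[C@H](OCc2ccc(OC)cc2)[C@H]1[C@](C)(O)CCC=O
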